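The readings stem from a simulated flask on assumed constants, noise included.

Saturday's run with 60 mM of initiator and Monday's with 240 mM ended level, 41.8% against 41.7% at 6.00 h, so I read from them one pace, 0.160 M/h, and took it as the pace at which solid reagent enters solution, the likely rate-limiting step.

| setting | Saturday's | Monday's | Sunday's | flask |
|---|---|---|---|---|
| substrate | 2.3 M | 2.3 M | 2.3 M | 2.3 M |
| solid reagent | 1.61 M | 1.61 M | 0.81 M | 1.61 M |
| initiator | 60 mM | 240 mM | 120 mM | 120 mM |
| remark | run made earlier | run made earlier | run made earlier |  |
| time |  |  |  | 6.0 h |

| run | time / h | product / % |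
|---|---|---|
| Saturday's | 0.500 | 3.8 |
| Saturday's | 0.833 | 6.0 |
| Saturday's | 1.33 | 9.1 |
| Saturday's | 2.00 | 13.5 |
| Saturday's | 4.00 | 28.1 |
| Saturday's | 6.00 | 41.8 |
| Monday's | 0.500 | 3.5 |
| Monday's | 0.833 | 5.6 |
| Monday's | 1.33 | 9.7 |
| Monday's | 2.00 | 13.7 |
| Monday's | 4.00 | 28.0 |
| Monday's | 6.00 | 41.7 |
| Sunday's | 1.33 | 9.4 |
| Sunday's | 2.50 | 17.3 |
| Sunday's | 4.00 | 28.2 |
| Sunday's | 5.00 | 35.1 |
| Sunday's | 6.00 | 35.1 |

(standard deviation of a reading: 0.3 percentage points)

- as a solid, counted per litre of solution: solid reagent
- at the start none of the solid reagent is in solution
- coupling partner is what solid reagent becomes in solution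

- amount of product at 6.0 h, in percent of the substrate charged
- concentration of coupling partner in solution at 6.0 h, in percent of saturation

I followed one dissolved molecule of coupling partner to its fork, into product or lost, and Sunday's plateau gave a reading of 0.997 for the ratio of product formed to solid reagent charged, so I counted the lost branch as small. Turning the question round, the flask could leave the line if its solid were gone before 6.0 h. Its c(solid reagent) charge over that pace gives 10.0 h, its run-out time, longer than 6.0 h, while the same reckoning for Sunday's run gave 5.06 h, close to the 5.00 h by which its readings had stopped rising. I therefore expected the flask on the line.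

The forecast said 41.8% and 1% of saturation, reasoning from “supply-limited dissolution, with the partner consumed as fast as it enters solution”.

The flask gave 41.7% and 0%, so the forecast held, with 40.5% of its solid left at 6.00 h against the 40.0% that the run-out time gives.

    initiator → 2 initiating radical (k = 0.0560 /h)
    substrate + initiating radical → capped initiator + first chain carrier (k = 7.60 × 10⁶ /M/h)
    coupling partner + first chain carrier → product + second chain carrier (k = 3.20 × 10⁵ /M/h)
    substrate + second chain carrier → by-product + first chain carrier (k = 1.00 × 10⁷ /M/h)
    2 second chain carrier → ended chains (k = 9.50 × 10⁶ /M/s)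
    solid reagent ⇌ coupling partner, rate k6*(cs6 - [coupling partner]) while solid is left; crystals form when [coupling partner] > cs6 (solubility = 0.340 M, k = 0.470 /h)
    coupling partner → decomposed reagent (k = 0.540 /h)

The flask's product stood level with the 41.7% that going into solution can deliver by 6.0 h into a solution kept empty. The decay of coupling partner, taken by that step alone, has a half-life of 1.3 h, short against 6.0 h, yet it made no difference to the flask's yield, and decomposed reagent stood at 1.36 × 10⁻⁴ M at 6.00 h.

In a neighbour flask with 0.40 M of solid reagent, the run-out time is 2.50 h, shorter than 6.0 h, which puts the stop at 17.3%. That neighbour flask gave 17.4%, with the solid as limiting reagent at 0%.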